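**Plan**

- Numbering used in all explanations: ring C1 carries the side chain, C2 the 4-hydroxy-3-methoxyphenyl ring, C3 is CH2, C4=C5 is the ring alkene, C6 carries the 3,4-dimethoxyphenyl ring; chain C7 is the ketone carbon, C8 the central CH, C9 the enol carbon.
- Cuts, in retrosynthetic order: C8–C9 (acylation of a C1 methyl ketone by a feruloyl unit); C7=O back to a C7=C8 vinyl group and C4=C5 back to a C5 ketone; then C1–C7 and C6–aryl together.
- Enabling feature: with C5 as a carbonyl, C5/C6/C1 are the C=O, α- and β-carbons of a cyclohexenone whose γ-carbon C2 already bears its aryl ring, so the vinyl group and the dimethoxyphenyl ring can be added across C1 and C6 in one flask.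
- Forward: no ring is built. The carbocycle (ring A) is bought as a cyclohexenyl boronate and joined to the guaiacol ring by Suzuki coupling. Then follow hydrogenation, desymmetrisation to the enone, the three-component step, ketone to C4=C5 alkene, vinyl to acetyl, feruloylation and deprotection.
- Stereochemistry: C2 from enantioselective deprotonation by a chiral lithium amide; C1 from conjugate addition anti to the C2 aryl group; C6 from equilibration of the α-aryl ketone to the all-equatorial isomer.

Key step: step 7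

Assumption 1: the target is drawn as one tautomer of a rapidly equilibrating chelated keto-enol; the route delivers that equilibrium mixture.
Assumption 2: the (R,R)-amide is taken to give the (S)-silyl enol ether, by analogy with 4-alkylcyclohexanones; if analysis shows the opposite sense, the (S,S)-amine is used in the same way.

**Route**

Step 1
Reactants: 1 4-bromo-2-methoxyphenol; 2 2-(1,4-dioxaspiro[4.5]dec-7-en-8-yl)-4,4,5,5-tetramethyl-1,3,2-dioxaborolane
Product: 3 4-(1,4-dioxaspiro[4.5]dec-7-en-8-yl)-2-methoxyphenol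
Conditions: Pd(dppf)Cl2 (3 mol %), K2CO3 (3 equiv), 1,4-dioxane/H2O 4:1, 90 °C
Reagents that add atoms: none
Why: Suzuki–Miyaura coupling of an aryl bromide with an alkenyl pinacol boronate is reliable; the phenol is carried as its phenoxide under carbonate and the ketal is inert to base.

Step 2
Reactants: 3 4-(1,4-dioxaspiro[4.5]dec-7-en-8-yl)-2-methoxyphenol
Product: 4 4-(1,4-dioxaspiro[4.5]decan-8-yl)-2-methoxyphenol
Conditions: H2 (1 atm), 10% Pd/C, EtOAc, rt
Reagents that add atoms: none
Why: Heterogeneous catalytic hydrogenation saturates the trisubstituted styrene-type alkene without touching arene or ketal; the product is achiral, so no stereochemical question arises.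

Step 3
Reactants: 4 4-(1,4-dioxaspiro[4.5]decan-8-yl)-2-methoxyphenol
Product: 5 4-(4-hydroxy-3-methoxyphenyl)cyclohexan-1-one
Conditions: 2 M aq. HCl, THF, rt
Reagents that add atoms: water, O
Why: Acid-catalysed ketal hydrolysis frees the ketone, and it is done before any acid-labile protecting group is present.

Step 4
Reactants: 5 4-(4-hydroxy-3-methoxyphenyl)cyclohexan-1-one
Product: 6 4-[3-methoxy-4-(methoxymethoxy)phenyl]cyclohexan-1-one
Conditions: MOMCl, i-Pr2NEt, CH2Cl2, 0 °C → rt
Reagents that add atoms: chloromethyl methyl ether, COCCl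
Why: O-alkylation of the phenol (methoxymethyl ether formation) installs a group that withstands the amide bases, organometallics, hydride, xanthate chemistry and heat ahead and is removed by mild acid at the end.

Step 5
Reactants: 6 4-[3-methoxy-4-(methoxymethoxy)phenyl]cyclohexan-1-one
Product: 8 trimethyl{[(4S)-4-[3-methoxy-4-(methoxymethoxy)phenyl]cyclohex-1-en-1-yl]oxy}silane, via lithium enolate 7 (not isolated)
Conditions: (R,R)-bis(1-phenylethyl)amine (1.2 equiv), n-BuLi (1.15 equiv), THF, −78 °C; Me3SiCl (5 equiv), then 6 added slowly, −78 °C; Et3N, aq. NaHCO3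
Reagents that add atoms: chlorotrimethylsilane, C[Si](C)(C)Cl
Why: Enantiotopic-proton-selective deprotonation of the symmetric ketone by the homochiral lithium amide with internal Me3SiCl quench (asymmetric deprotonation/silyl enol ether formation) sets the aryl-bearing carbon, the later C2, under control of the chiral base, the enolate being trapped before it can equilibrate.

Step 6
Reactants: 8 trimethyl{[(4S)-4-[3-methoxy-4-(methoxymethoxy)phenyl]cyclohex-1-en-1-yl]oxy}silane
Product: 9 (4S)-4-[3-methoxy-4-(methoxymethoxy)phenyl]cyclohex-2-en-1-one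
Conditions: Pd(OAc)2 (1.05 equiv), MeCN, rt
Reagents that add atoms: none
Why: Saegusa–Ito oxidation (palladation of the silyl enol ether, β-hydride elimination) places the double bond on the side marked by the enol ether, so the C2 stereocentre passes unchanged into the enone.

Step 7
Reactants: 9 (4S)-4-[3-methoxy-4-(methoxymethoxy)phenyl]cyclohex-2-en-1-one; 10 vinylmagnesium bromide; 11 4-bromo-1,2-dimethoxybenzene
Product: 14 (2R,3R,4S)-2-(3,4-dimethoxyphenyl)-3-ethenyl-4-[3-methoxy-4-(methoxymethoxy)phenyl]cyclohexan-1-one, via bromomagnesium enolate 12 (not isolated), via chlorozinc enolate 13 (not isolated)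
Conditions: CuBr·SMe2 (10 mol %), 10 (1.2 equiv, slow addition), THF, −78 → −40 °C; ZnCl2 (1.3 equiv), −40 °C → rt; 11 (1.5 equiv), Pd2(dba)3 (2.5 mol %), P(t-Bu)3 (10 mol %), rt → 50 °C; aq. NH4Cl
Reagents that add atoms: none
Why: The copper-catalysed addition transfers the vinyl group to the β-carbon C1 and leaves bromomagnesium enolate 12 with its double bond fixed between C5 and C6; exchange with ZnCl2 gives the less basic chlorozinc enolate 13, which transmetalates to the arylpalladium bromide formed by oxidative addition of 11 to zerovalent palladium, and reductive elimination makes the C6–aryl bond. The closest known reaction type is the one-flask copper-catalysed conjugate addition of a Grignard reagent to a cyclohexenone followed by palladium/trialkylphosphine-catalysed α-arylation of the derived zinc enolate (a Negishi-type enolate coupling). No ring is closed. The C1 stereocentre is set by the substrate: the organocopper reagent attacks the enone face opposite the neighbouring C2 aryl group, giving the trans relationship typical of 4-substituted cyclohexenones. The C6 stereocentre is set under thermodynamic control, since the α-aryl ketone enolises readily and settles with the aryl group equatorial, trans to the vinyl group (brief treatment with DBU completes this if needed). The step needs arylation at C6 and not C4, and coupling of the enolate and not of the vinyl metal or the vinyl group; the first is secured by the regiodefined, weakly basic zinc enolate that does not equilibrate, the second by only a slight excess of Grignard reagent, an excess of the bromide and a temperature at which Heck insertion is slow.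

Step 8
Reactants: 14 (2R,3R,4S)-2-(3,4-dimethoxyphenyl)-3-ethenyl-4-[3-methoxy-4-(methoxymethoxy)phenyl]cyclohexan-1-one
Product: 15 (1R,2R,3R,4S)-2-(3,4-dimethoxyphenyl)-3-ethenyl-4-[3-methoxy-4-(methoxymethoxy)phenyl]cyclohexan-1-ol
Conditions: Li[HB(s-Bu)3], THF, −78 °C; H2O
Reagents that add atoms: none
Why: Ketone reduction with the bulky trialkylborohydride delivers hydride along the equatorial trajectory of the all-equatorial chair, so the new C5 stereocentre should carry an axial hydroxyl cis to the C6 aryl group (reagent approach control); it serves only to fix the geometry of the coming elimination.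

Step 9
Reactants: 15 (1R,2R,3R,4S)-2-(3,4-dimethoxyphenyl)-3-ethenyl-4-[3-methoxy-4-(methoxymethoxy)phenyl]cyclohexan-1-ol
Product: 18 O-[(1R,2R,3R,4S)-2-(3,4-dimethoxyphenyl)-3-ethenyl-4-[3-methoxy-4-(methoxymethoxy)phenyl]cyclohexyl] S-methyl carbonodithioate, via sodium alkoxide 16 (not isolated), via sodium xanthate salt 17 (not isolated)
Conditions: NaH, imidazole (cat.), THF, 0 °C → rt; CS2; MeI, rt
Reagents that add atoms: carbon disulfide, S=C=S; iodomethane, CI
Why: Xanthate ester formation (alkoxide addition to CS2, then S-methylation) is standard for hindered secondary alcohols and keeps the axial C5–O configuration.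

Step 10
Reactants: 18 O-[(1R,2R,3R,4S)-2-(3,4-dimethoxyphenyl)-3-ethenyl-4-[3-methoxy-4-(methoxymethoxy)phenyl]cyclohexyl] S-methyl carbonodithioate
Product: 19 (3R,4R,5S)-3-(3,4-dimethoxyphenyl)-4-ethenyl-5-[3-methoxy-4-(methoxymethoxy)phenyl]cyclohex-1-ene
Conditions: Ph2O, 190 °C, Ar
Reagents that add atoms: none
Why: Chugaev elimination is a thermal syn process through a six-membered transition state; only the equatorial C4–H is cis to the axial xanthate, the benzylic C6–H being trans-diaxial, so the C4=C5 alkene should form regiospecifically while C1, C2 and C6 stay untouched.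

Step 11
Reactants: 19 (3R,4R,5S)-3-(3,4-dimethoxyphenyl)-4-ethenyl-5-[3-methoxy-4-(methoxymethoxy)phenyl]cyclohex-1-ene
Product: 20 1-[(1R,2R,6S)-2-(3,4-dimethoxyphenyl)-6-[3-methoxy-4-(methoxymethoxy)phenyl]cyclohex-3-en-1-yl]ethan-1-one
Conditions: PdCl2 (20 mol %), CuCl (1 equiv), O2 (1 atm), DMF/H2O 7:1, rt
Reagents that add atoms: water, O
Why: Tsuji–Wacker oxidation (hydroxypalladation at the internal carbon of the monosubstituted alkene, β-hydride elimination) gives the methyl ketone while the much less reactive 1,2-disubstituted ring alkene is left; CuCl/O2 reoxidises palladium, and C1, now α to the ketone, already has the thermodynamically favoured configuration trans to both neighbours.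

Step 12
Reactants: 21 ferulic acid
Product: 22 methoxymethyl (E)-3-[3-methoxy-4-(methoxymethoxy)phenyl]prop-2-enoate
Conditions: MOMCl (2.5 equiv), i-Pr2NEt (3 equiv), CH2Cl2, 0 °C → rt
Reagents that add atoms: chloromethyl methyl ether, COCCl
Why: Exhaustive O-alkylation of phenol and carboxylic acid with chloromethyl methyl ether avoids any selectivity problem between the two acidic groups.

Step 13
Reactants: 22 methoxymethyl (E)-3-[3-methoxy-4-(methoxymethoxy)phenyl]prop-2-enoate
Product: 23 (E)-3-[3-methoxy-4-(methoxymethoxy)phenyl]prop-2-enoic acid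
Conditions: LiOH, THF/H2O 3:1, rt; then 1 M HCl to pH 3–4, 0 °C
Reagents that add atoms: lithium hydroxide, [Li+].[OH-]
Why: Saponification cleaves the methoxymethyl ester rapidly while the aryl methoxymethyl ether is stable to base, and cold, brief acidification leaves it intact.

Step 14
Reactants: 20 1-[(1R,2R,6S)-2-(3,4-dimethoxyphenyl)-6-[3-methoxy-4-(methoxymethoxy)phenyl]cyclohex-3-en-1-yl]ethan-1-one; 23 (E)-3-[3-methoxy-4-(methoxymethoxy)phenyl]prop-2-enoic acid
Product: 26 (2Z,4E)-1-[(1R,2R,6S)-2-(3,4-dimethoxyphenyl)-6-[3-methoxy-4-(methoxymethoxy)phenyl]cyclohex-3-en-1-yl]-3-hydroxy-5-[3-methoxy-4-(methoxymethoxy)phenyl]penta-2,4-dien-1-one, via acyl imidazole 24 (not isolated), via lithium enolate 25 (not isolated)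
Conditions: 23, 1,1'-carbonyldiimidazole, THF, rt (separate flask); 20, LiN(SiMe3)2 (2.2 equiv), THF, −78 °C; imidazolide solution added, −78 → 0 °C; aq. NH4Cl
Reagents that add atoms: none
Why: Crossed Claisen-type C-acylation: the kinetic lithium enolate forms at the unhindered methyl group and not at the crowded C1 methine, adds to the carbonyl of the acyl imidazolide, and the second equivalent of base holds the product as its diketonate, released on work-up as the chelated Z-enol with the E-alkene of the acid retained.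

Step 15
Reactants: 26 (2Z,4E)-1-[(1R,2R,6S)-2-(3,4-dimethoxyphenyl)-6-[3-methoxy-4-(methoxymethoxy)phenyl]cyclohex-3-en-1-yl]-3-hydroxy-5-[3-methoxy-4-(methoxymethoxy)phenyl]penta-2,4-dien-1-one
Product: 27 (2Z,4E)-1-[(1R,2R,6S)-2-(3,4-dimethoxyphenyl)-6-(4-hydroxy-3-methoxyphenyl)cyclohex-3-en-1-yl]-3-hydroxy-5-(4-hydroxy-3-methoxyphenyl)penta-2,4-dien-1-one
Conditions: HCl (1.25 M in MeOH), MeOH/THF, rt
Reagents that add atoms: none
Why: Acid-catalysed transacetalisation in methanol (methoxymethyl ether cleavage) frees both phenols; the chelated enol, the isolated ring alkene and the already thermodynamic C1 configuration should tolerate dilute methanolic acid at room temperature.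

**Compound list**

1 | 4-bromo-2-methoxyphenol | COc1cc(Br)ccc1O | starting material
2 | 2-(1,4-dioxaspiro[4.5]dec-7-en-8-yl)-4,4,5,5-tetramethyl-1,3,2-dioxaborolane | CC1(C)OB(OC1(C)C)C1=CCC2(CC1)OCCO2 | starting material
3 | 4-(1,4-dioxaspiro[4.5]dec-7-en-8-yl)-2-methoxyphenol | COc1cc(ccc1O)C1=CCC2(CC1)OCCO2 | intermediate
4 | 4-(1,4-dioxaspiro[4.5]decan-8-yl)-2-methoxyphenol | COc1cc(ccc1O)C1CCC2(CC1)OCCO2 | intermediate
5 | 4-(4-hydroxy-3-methoxyphenyl)cyclohexan-1-one | COc1cc(ccc1O)C1CCC(=O)CC1 | intermediate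
6 | 4-[3-methoxy-4-(methoxymethoxy)phenyl]cyclohexan-1-one | COCOc1ccc(cc1OC)C1CCC(=O)CC1 | intermediate
7 | lithium (4S)-4-[3-methoxy-4-(methoxymethoxy)phenyl]cyclohex-1-en-1-olate | [Li]OC1=CC[C@@H](c2ccc(OCOC)c(OC)c2)CC1 | intermediate
8 | trimethyl{[(4S)-4-[3-methoxy-4-(methoxymethoxy)phenyl]cyclohex-1-en-1-yl]oxy}silane | C[Si](C)(C)OC1=CC[C@@H](c2ccc(OCOC)c(OC)c2)CC1 | intermediate
9 | (4S)-4-[3-methoxy-4-(methoxymethoxy)phenyl]cyclohex-2-en-1-one | O=C1CC[C@H](c2ccc(OCOC)c(OC)c2)C=C1 | intermediate
10 | vinylmagnesium bromide | C=C[Mg]Br | starting material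
11 | 4-bromo-1,2-dimethoxybenzene | COc1ccc(Br)cc1OC | starting material
12 | bromomagnesium (3R,4S)-3-ethenyl-4-[3-methoxy-4-(methoxymethoxy)phenyl]cyclohex-1-en-1-olate | C=C[C@@H]1[C@@H](c2ccc(OCOC)c(OC)c2)CCC(O[Mg]Br)=C1 | intermediate
13 | chlorozinc (3R,4S)-3-ethenyl-4-[3-methoxy-4-(methoxymethoxy)phenyl]cyclohex-1-en-1-olate | C=C[C@@H]1[C@@H](c2ccc(OCOC)c(OC)c2)CCC(O[Zn]Cl)=C1 | intermediate
14 | (2R,3R,4S)-2-(3,4-dimethoxyphenyl)-3-ethenyl-4-[3-methoxy-4-(methoxymethoxy)phenyl]cyclohexan-1-one | C=C[C@@H]1[C@@H](c2ccc(OCOC)c(OC)c2)CCC(=O)[C@H]1c3ccc(OC)c(OC)c3 | intermediate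
15 | (1R,2R,3R,4S)-2-(3,4-dimethoxyphenyl)-3-ethenyl-4-[3-methoxy-4-(methoxymethoxy)phenyl]cyclohexan-1-ol | C=C[C@@H]1[C@@H](c2ccc(OCOC)c(OC)c2)CC[C@@H](O)[C@H]1c3ccc(OC)c(OC)c3 | intermediate
16 | sodium (1R,2R,3R,4S)-2-(3,4-dimethoxyphenyl)-3-ethenyl-4-[3-methoxy-4-(methoxymethoxy)phenyl]cyclohexan-1-olate | C=C[C@@H]1[C@@H](c2ccc(OCOC)c(OC)c2)CC[C@@H]([O-])[C@H]1c3ccc(OC)c(OC)c3.[Na+] | intermediate
17 | sodium O-[(1R,2R,3R,4S)-2-(3,4-dimethoxyphenyl)-3-ethenyl-4-[3-methoxy-4-(methoxymethoxy)phenyl]cyclohexyl] carbonodithioate | C=C[C@@H]1[C@@H](c2ccc(OCOC)c(OC)c2)CC[C@@H](OC(=S)[S-])[C@H]1c3ccc(OC)c(OC)c3.[Na+] | intermediate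
18 | O-[(1R,2R,3R,4S)-2-(3,4-dimethoxyphenyl)-3-ethenyl-4-[3-methoxy-4-(methoxymethoxy)phenyl]cyclohexyl] S-methyl carbonodithioate | C=C[C@@H]1[C@@H](c2ccc(OCOC)c(OC)c2)CC[C@@H](OC(=S)SC)[C@H]1c3ccc(OC)c(OC)c3 | intermediate
19 | (3R,4R,5S)-3-(3,4-dimethoxyphenyl)-4-ethenyl-5-[3-methoxy-4-(methoxymethoxy)phenyl]cyclohex-1-ene | C=C[C@@H]1[C@@H](c2ccc(OCOC)c(OC)c2)CC=C[C@H]1c3ccc(OC)c(OC)c3 | intermediate
20 | 1-[(1R,2R,6S)-2-(3,4-dimethoxyphenyl)-6-[3-methoxy-4-(methoxymethoxy)phenyl]cyclohex-3-en-1-yl]ethan-1-one | CC(=O)[C@@H]1[C@@H](c2ccc(OCOC)c(OC)c2)CC=C[C@H]1c3ccc(OC)c(OC)c3 | intermediate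
21 | ferulic acid, (E)-3-(4-hydroxy-3-methoxyphenyl)prop-2-enoic acid | COc1cc(/C=C/C(O)=O)ccc1O | starting material
22 | methoxymethyl (E)-3-[3-methoxy-4-(methoxymethoxy)phenyl]prop-2-enoate | COCOC(=O)/C=C/c1ccc(OCOC)c(OC)c1 | intermediate
23 | (E)-3-[3-methoxy-4-(methoxymethoxy)phenyl]prop-2-enoic acid | COCOc1ccc(/C=C/C(=O)O)cc1OC | intermediate
24 | (E)-1-(1H-imidazol-1-yl)-3-[3-methoxy-4-(methoxymethoxy)phenyl]prop-2-en-1-one | COCOc1ccc(/C=C/C(=O)n2ccnc2)cc1OC | intermediate
25 | lithium 1-[(1R,2R,6S)-2-(3,4-dimethoxyphenyl)-6-[3-methoxy-4-(methoxymethoxy)phenyl]cyclohex-3-en-1-yl]ethen-1-olate | C=C(O[Li])[C@@H]1[C@@H](c2ccc(OCOC)c(OC)c2)CC=C[C@H]1c3ccc(OC)c(OC)c3 | intermediate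
26 | (2Z,4E)-1-[(1R,2R,6S)-2-(3,4-dimethoxyphenyl)-6-[3-methoxy-4-(methoxymethoxy)phenyl]cyclohex-3-en-1-yl]-3-hydroxy-5-[3-methoxy-4-(methoxymethoxy)phenyl]penta-2,4-dien-1-one | COCOc1ccc(/C=C/C(O)=C/C(=O)[C@@H]2[C@@H](c3ccc(OCOC)c(OC)c3)CC=C[C@H]2c4ccc(OC)c(OC)c4)cc1OC | intermediate
27 | (2Z,4E)-1-[(1R,2R,6S)-2-(3,4-dimethoxyphenyl)-6-(4-hydroxy-3-methoxyphenyl)cyclohex-3-en-1-yl]-3-hydroxy-5-(4-hydroxy-3-methoxyphenyl)penta-2,4-dien-1-one | COc1cc(/C=C/C(O)=C/C(=O)[C@@H]2[C@@H](c3ccc(O)c(OC)c3)CC=C[C@H]2c2ccc(OC)c(OC)c2)ccc1O | target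

**Count and risks**

Total steps: 15. Longest linear sequence: 13 steps (steps 1–11, 14 and 15, from 1 to 27); steps 12 and 13 are the side branch.

Steps most likely to fail:

1. Step 7. Magnesium-to-zinc exchange may be incomplete, or proton transfer between the α-aryl ketone and unreacted enolate may move the enolate or cause double arylation; residual vinyl metal may also be cross-coupled in place of the enolate. Fallback, from 9 back to 14, with the aryl group put on first: α-iodination of 9 (I2, pyridine, CH2Cl2) should give (4S)-2-iodo-4-[3-methoxy-4-(methoxymethoxy)phenyl]cyclohex-2-en-1-one F1. Suzuki–Miyaura coupling with (3,4-dimethoxyphenyl)boronic acid (Pd2(dba)3, AsPh3, Ag2O, THF/H2O, rt) should give (4S)-2-(3,4-dimethoxyphenyl)-4-[3-methoxy-4-(methoxymethoxy)phenyl]cyclohex-2-en-1-one F2. Conjugate addition of the vinyl group (10, CuBr·SMe2, Me3SiCl, THF, −78 °C), anti to the C2 aryl group, then acidic hydrolysis of the silyl enol ether and equilibration with DBU, returns to 14.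

2. Step 5. Discrimination between the two enantiotopic α-methylene groups may be incomplete, or the enolate may partly equilibrate before silylation, so that material of insufficient enantiomeric purity enters the key step. Recrystallisation of 9 or 14 is the first remedy. Fallback, from 6 back to 9, by resolution in place of asymmetric deprotonation: LiN(i-Pr)2/Me3SiCl (THF, −78 °C) gives racemic trimethyl{[4-[3-methoxy-4-(methoxymethoxy)phenyl]cyclohex-1-en-1-yl]oxy}silane F3, and Pd(OAc)2 in MeCN gives racemic 4-[3-methoxy-4-(methoxymethoxy)phenyl]cyclohex-2-en-1-one F4. Preparative chromatography on a chiral stationary phase separates 9 from (4R)-4-[3-methoxy-4-(methoxymethoxy)phenyl]cyclohex-2-en-1-one F5, which is hydrogenated (H2, Pd/C) back to 6 and recycled.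

3. Step 11. Hydroxypalladation at the hindered vinyl group may be slow, so that palladium hydride-mediated migration of either double bond or attack on the ring alkene competes. Fallback, from 19 back to 20, by radical hydration in place of palladium oxidation: Mukaiyama hydration (Co(acac)2, PhSiH3, O2, i-PrOH/THF, rt) is expected to give the Markovnikov alcohol 1-[(1R,2R,6S)-2-(3,4-dimethoxyphenyl)-6-[3-methoxy-4-(methoxymethoxy)phenyl]cyclohex-3-en-1-yl]ethan-1-ol F6 as both carbinol epimers, and Dess–Martin periodinane (CH2Cl2, NaHCO3, rt) oxidises it to 20.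

**Further compounds**

F1 | step 7 | (4S)-2-iodo-4-[3-methoxy-4-(methoxymethoxy)phenyl]cyclohex-2-en-1-one | O=C1CC[C@H](c2ccc(OCOC)c(OC)c2)C=C1I
F2 | step 7 | (4S)-2-(3,4-dimethoxyphenyl)-4-[3-methoxy-4-(methoxymethoxy)phenyl]cyclohex-2-en-1-one | O=C1CC[C@H](c2ccc(OCOC)c(OC)c2)C=C1c3ccc(OC)c(OC)c3
F3 | step 5 | racemic trimethyl{[4-[3-methoxy-4-(methoxymethoxy)phenyl]cyclohex-1-en-1-yl]oxy}silane | C[Si](C)(C)OC1=CCC(c2ccc(OCOC)c(OC)c2)CC1
F4 | step 5 | racemic 4-[3-methoxy-4-(methoxymethoxy)phenyl]cyclohex-2-en-1-one | O=C1CCC(c2ccc(OCOC)c(OC)c2)C=C1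
F5 | step 5 | (4R)-4-[3-methoxy-4-(methoxymethoxy)phenyl]cyclohex-2-en-1-one | O=C1CC[C@@H](c2ccc(OCOC)c(OC)c2)C=C1
F6 | step 11 | 1-[(1R,2R,6S)-2-(3,4-dimethoxyphenyl)-6-[3-methoxy-4-(methoxymethoxy)phenyl]cyclohex-3-en-1-yl]ethan-1-ol (both carbinol epimers) | CC(O)[C@@H]1[C@@H](c2ccc(OCOC)c(OC)c2)CC=C[C@H]1c3ccc(OC)c(OC)c3
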